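**Retrosynthetic overview**
- The route rests on the 2-pyranone ring (C4a, C5, O6, C7, C8, C8a). It has the connectivity of a lactonised tert-butyl 3-oxoalk-4-ynoate, and the oxygen on C8a (O1) lies six atoms from C2, the β-carbon of the side-chain ketone.
- Key disconnection: O6–C7 and O1–C2 are opened together to an acyclic ynone keto ester that carries the (E)-enone. Forward, gold closes the pyranone ring first and the freed C8a hydroxyl closes the dihydropyran ring second, in one flask; C2 is set there.
- The acyclic precursor comes from a lactol by Wittig olefination with a keto-stabilised ylide. The lactol comes from an alkynyl β-keto ester and cinnamaldehyde by amine-catalysed Michael addition, which sets C4.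
- The keto ester is made from cinnamaldehyde (Corey–Fuchs homologation to the enynoate, then Claisen condensation with tert-butyl acetate); the ylide from 3-phenylpropanoyl chloride.

Key step: step 7

Remark: the Michael adduct is taken to be isolated as its lactol (both anomers), and the key-step precursor as a mixture of the two epimers at the keto ester α-carbon plus enol; neither matters, because that carbon becomes sp2 (C4a).
Remark: the sense of induction in step 5 is assumed from the usual shielding model of diarylprolinol silyl ethers (attack anti to the CPh2OTMS group of the E,s-trans iminium ion); if the opposite sense were found, the (R)-catalyst would be used.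

**Route**

Step 1
Reactants: 1 (E)-cinnamaldehyde
Product: 2 [(1E)-4,4-dibromobuta-1,3-dien-1-yl]benzene
Conditions: CBr4, PPh3, Zn, CH2Cl2, rt
Reagents that add atoms: carbon tetrabromide, BrC(Br)(Br)Br
Why: Corey–Fuchs dibromo-olefination, in which Ph3P=CBr2 formed in the flask olefinates the aldehyde in a Wittig reaction and leaves the E styryl alkene untouched.

Step 2
Reactants: 2 [(1E)-4,4-dibromobuta-1,3-dien-1-yl]benzene
Product: 4 methyl (4E)-5-phenylpent-4-en-2-ynoate, via lithium acetylide 3 (not isolated)
Conditions: n-BuLi (2.1 equiv), THF, −78 °C; then ClCO2Me, −78 to 0 °C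
Reagents that add atoms: methyl chloroformate, COC(Cl)=O
Why: second stage of the Corey–Fuchs alkyne synthesis (Br/Li exchange, Fritsch–Buttenberg–Wiechell rearrangement, deprotonation) should give acetylide 3, which is C-acylated by the chloroformate.

Step 3
Reactants: 4 methyl (4E)-5-phenylpent-4-en-2-ynoate; 5 tert-butyl acetate
Product: 6 tert-butyl (6E)-3-oxo-7-phenylhept-6-en-4-ynoate
Conditions: 5 and LiN(i-Pr)2 (2.2 equiv each), THF, −78 °C; then 4, −78 °C; aq. HCl (1 M) quench at 0 °C
Reagents that add atoms: none
Why: crossed Claisen condensation, in which the lithium enolate of tert-butyl acetate adds 1,2 to the ynoate ester carbonyl under kinetic control and the second equivalent of enolate stores the product as its unreactive enolate until the quench.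

Step 4
Reactants: 7 3-phenylpropanoyl chloride
Product: 8 4-phenyl-1-(triphenylphosphoranylidene)butan-2-one
Conditions: Ph3PCH3Br (2 equiv), n-BuLi (2 equiv), THF, 0 °C; then 7, 0 °C to rt
Reagents that add atoms: methyltriphenylphosphonium bromide, C[P+](c1ccccc1)(c1ccccc1)c1ccccc1.[Br-]
Why: C-acylation of methylidenetriphenylphosphorane by the acid chloride with transylidation (the second equivalent of ylide deprotonates the acylphosphonium salt) is the standard way to an isolable keto-stabilised Wittig reagent.

Step 5
Reactants: 6 tert-butyl (6E)-3-oxo-7-phenylhept-6-en-4-ynoate; 1 (E)-cinnamaldehyde (1.5 equiv)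
Product: 10 tert-butyl (4S)-2-hydroxy-4-phenyl-6-[(3E)-4-phenylbut-3-en-1-yn-1-yl]-3,4-dihydro-2H-pyran-5-carboxylate (lactol; both anomers), via open-chain aldehyde 9 (not isolated)
Conditions: (S)-2-[diphenyl(trimethylsilyloxy)methyl]pyrrolidine (15 mol %), PhCO2H (15 mol %), toluene, 0 °C; catalyst, acid and 1 premixed, 6 added last
Reagents that add atoms: none
Why: iminium-catalysed Michael addition of a β-keto ester to an enal, in which the CPh2OTMS group shields one face of the E,s-trans iminium ion so that the enol of 6 should add anti to it and set the benzylic centre as (3R) in 9 [(4S) in 10], the ketone enol oxygen then traps the aldehyde as the lactol and takes the adduct out of the retro-Michael equilibrium, and premixing keeps the amine bound as iminium ion and away from the alkynone.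

Step 6
Reactants: 10 tert-butyl (4S)-2-hydroxy-4-phenyl-6-[(3E)-4-phenylbut-3-en-1-yn-1-yl]-3,4-dihydro-2H-pyran-5-carboxylate; 8 4-phenyl-1-(triphenylphosphoranylidene)butan-2-one (1.3 equiv)
Product: 11 tert-butyl (3R,5E)-7-oxo-3,9-diphenyl-2-[(4E)-5-phenylpent-4-en-2-ynoyl]non-5-enoate (α-epimers and enol)
Conditions: PhCO2H (10 mol %), CH2Cl2, rt
Reagents that add atoms: none
Why: Wittig olefination of the open-chain aldehyde tautomer with a keto-stabilised ylide, which should give the E-enone and, being neutral and salt-free, should leave the alkynone, the tert-butyl ester and the benzylic stereocentre alone.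

Step 7
Reactants: 11 tert-butyl (3R,5E)-7-oxo-3,9-diphenyl-2-[(4E)-5-phenylpent-4-en-2-ynoyl]non-5-enoate
Product: 13 katsumadain A [(2S,4S)-2-(2-oxo-4-phenylbutyl)-4-phenyl-7-[(E)-2-phenylethenyl]-3,4-dihydro-2H,5H-pyrano[4,3-b]pyran-5-one], via hydroxypyranone 12 (not isolated)
Conditions: Ph3PAuNTf2 (5 mol %), CH2Cl2/AcOH (10:1), rt; then evaporate, DBU (0.5 equiv), THF, rt
Reagents that add atoms: none
Why: Proposed new method: cationic monovalent gold should π-activate the ynone alkyne of 11 so that the tert-butyl ester carbonyl oxygen attacks the styryl-bearing carbon C7 (O6–C7), the 2-tert-butoxypyrylium so formed loses isobutene and protodeauration leaves hydroxypyranone 12, whose acidic C8a hydroxyl then adds under DBU to the β-carbon of the (E)-enone (O1–C2). The closest known reactions are the gold-catalysed cyclisation of tert-butyl 3-oxoalk-4-ynoates to 4-hydroxy-2-pyranones and the base-mediated oxa-Michael closure of 4-hydroxy-2-pyranones that carry an enone on C3; untested is their combination on one substrate in one flask, with the enone present while gold acts. The pyranone ring closes 6-endo-dig and the dihydropyran ring 6-exo-trig. The one new stereocentre, C2, is controlled by C4 under equilibrating conditions: the C4 phenyl should sit pseudoaxial to avoid allylic strain with the C5 carbonyl and the ketone chain on C2 equatorial, which is the 2,4-trans (2S,4S) isomer. The step needs 6-endo over 5-exo attack, which the ynone polarisation and the cation-stabilising styryl group on C7 secure, and it needs ring fusion through the C8a oxygen although the pyranone is an ambident nucleophile that could also close through its C5 carbonyl oxygen, which the reversibility of the oxa-Michael addition under DBU secures by draining the 4-pyranone isomer and the cis epimer into the more stable product. Both α-epimers and the enol of 11 converge because that carbon becomes sp2 C4a, and C4, which has no acidifying neighbour, is not touched.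

**Compound list**
1 | (E)-cinnamaldehyde | O=C/C=C/c1ccccc1 | starting material
2 | [(1E)-4,4-dibromobuta-1,3-dien-1-yl]benzene | BrC(Br)=C/C=C/c1ccccc1 | intermediate
3 | lithium (3E)-4-phenylbut-3-en-1-yn-1-ide | [Li]C#C/C=C/c1ccccc1 | intermediate (not isolated)
4 | methyl (4E)-5-phenylpent-4-en-2-ynoate | COC(=O)C#C/C=C/c1ccccc1 | intermediate
5 | tert-butyl acetate | CC(=O)OC(C)(C)C | starting material
6 | tert-butyl (6E)-3-oxo-7-phenylhept-6-en-4-ynoate | CC(C)(C)OC(=O)CC(=O)C#C/C=C/c1ccccc1 | intermediate
7 | 3-phenylpropanoyl chloride | O=C(Cl)CCc1ccccc1 | starting material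
8 | 4-phenyl-1-(triphenylphosphoranylidene)butan-2-one | O=C(CCc1ccccc1)C=P(c1ccccc1)(c1ccccc1)c1ccccc1 | intermediate
9 | tert-butyl (3R)-5-oxo-3-phenyl-2-[(4E)-5-phenylpent-4-en-2-ynoyl]pentanoate | CC(C)(C)OC(=O)C(C(=O)C#C/C=C/c1ccccc1)[C@H](c1ccccc1)CC=O | intermediate (not isolated)
10 | tert-butyl (4S)-2-hydroxy-4-phenyl-6-[(3E)-4-phenylbut-3-en-1-yn-1-yl]-3,4-dihydro-2H-pyran-5-carboxylate | CC(C)(C)OC(=O)C1=C(C#C/C=C/c2ccccc2)OC(O)C[C@H]1c1ccccc1 | intermediate
11 | tert-butyl (3R,5E)-7-oxo-3,9-diphenyl-2-[(4E)-5-phenylpent-4-en-2-ynoyl]non-5-enoate | CC(C)(C)OC(=O)C(C(=O)C#C/C=C/c1ccccc1)[C@H](c1ccccc1)C/C=C/C(=O)CCc1ccccc1 | intermediate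
12 | 4-hydroxy-3-[(1S,3E)-5-oxo-1,7-diphenylhept-3-en-1-yl]-6-[(E)-2-phenylethenyl]-2H-pyran-2-one | O=C(CCc1ccccc1)/C=C/C[C@@H](c1ccccc1)c1c(O)cc(/C=C/c2ccccc2)oc1=O | intermediate (not isolated)
13 | katsumadain A, (2S,4S)-2-(2-oxo-4-phenylbutyl)-4-phenyl-7-[(E)-2-phenylethenyl]-3,4-dihydro-2H,5H-pyrano[4,3-b]pyran-5-one | O=C(CCc1ccccc1)C[C@@H]1C[C@@H](c2ccccc2)c2c(cc(/C=C/c3ccccc3)oc2=O)O1 | target

**Step count**
Total steps: 7. Longest linear sequence: 6 steps (steps 1, 2, 3, 5, 6, 7); step 4 is a one-step side branch.

**Steps most likely to fail**

1. Step 7 (proposed new method).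
- What may go wrong: the enone or the enyne may divert or slow the gold catalyst; the tert-butyl group may be lost without ring closure, followed by decarboxylation; the alkyne may be attacked in the 5-exo sense; the oxa-Michael addition may close through the pyranone carbonyl oxygen or stop short of full equilibration to the trans isomer.
- Fallback (known reaction types, ring order arranged so that gold never meets the enone): set out from lactol 10, whose cyclic enol ether is a (Z)-3-alkoxy-enynoate with ester and alkyne held cis. Ph3PAuNTf2 in CH2Cl2/AcOH should lactonise it with loss of isobutene to the pyranone lactol (4S)-2-hydroxy-4-phenyl-7-[(E)-2-phenylethenyl]-3,4-dihydro-2H,5H-pyrano[4,3-b]pyran-5-one F1. Wittig olefination of F1 with ylide 8, followed by DBU-mediated oxa-Michael closure of the liberated C8a hydroxyl, gives 13, where the fallback rejoins the route.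

2. Step 5.
- What may go wrong: the secondary amine catalyst may add irreversibly to the alkynone of 6 and be depleted; reversible C–C bond formation may erode the enantiomeric purity of the benzylic centre.
- Fallback (pyranone made before the amine step): set out from keto ester 6. Ph3PAuNTf2 in CH2Cl2/AcOH should give 4-hydroxy-6-[(E)-2-phenylethenyl]-2H-pyran-2-one F2, which has no alkynone left. Its iminium-catalysed Michael addition to cinnamaldehyde 1 with the same (S)-catalyst gives the pyranone lactol F1, which is carried on with ylide 8 and DBU as in the first fallback and rejoins the route at 13.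

3. Step 6.
- What may go wrong: olefination may be slow because the aldehyde is held as the lactol; the freed keto ester enol oxygen may close onto the new enone so that the open chain is not obtained pure; retro-Michael cleavage under the basic ylide may erode the benzylic configuration.
- Fallback (ring order inverted instead of suppressing the closure): set out from lactol 10. Olefination with 8 followed by catalytic DBU is driven on to the O-cyclised enol ether tert-butyl (4S)-2-(2-oxo-4-phenylbutyl)-4-phenyl-6-[(3E)-4-phenylbut-3-en-1-yn-1-yl]-3,4-dihydro-2H-pyran-5-carboxylate F3 (both C2 epimers). F3 holds ester and alkyne cis on the ring alkene, so Ph3PAuNTf2 in CH2Cl2/AcOH should close the pyranone ring with loss of isobutene, and DBU equilibration at C2 then gives 13.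

**Further compounds**
F1 | step 7 | (4S)-2-hydroxy-4-phenyl-7-[(E)-2-phenylethenyl]-3,4-dihydro-2H,5H-pyrano[4,3-b]pyran-5-one | OC1C[C@@H](c2ccccc2)c2c(cc(/C=C/c3ccccc3)oc2=O)O1
F2 | step 5 | 4-hydroxy-6-[(E)-2-phenylethenyl]-2H-pyran-2-one | O=c1cc(O)cc(/C=C/c2ccccc2)o1
F3 | step 6 | tert-butyl (4S)-2-(2-oxo-4-phenylbutyl)-4-phenyl-6-[(3E)-4-phenylbut-3-en-1-yn-1-yl]-3,4-dihydro-2H-pyran-5-carboxylate | CC(C)(C)OC(=O)C1=C(C#C/C=C/c2ccccc2)OC(CC(=O)CCc2ccccc2)C[C@H]1c1ccccc1
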